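**Retrosynthetic overview**
1. The benzylic O–Si bond is cut last: the target is released from its triisopropylsilyl ether by fluoride.
2. The phenol C1–O bond is traced back to C1–H. C1 lies between the bromines on C2 and C6, the most acidic ring C–H, so lithiation, borylation and oxidation place the oxygen there.
3. The benzene ring, the only ring, is opened across C2–C3 and C4–C5 (Diels–Alder reaction, then loss of CO2). The strategy rests on reading C2(Br)–C1(H)–C6(Br)–C5(H) as the C3–C6 diene of 3,5-dibromo-2-pyrone and C3(Br)–C4(CH2O) as the two carbons of a silylated 3-bromopropargyl alcohol.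
4. The pyrone comes from coumalic acid by bromodecarboxylation; the bromoalkyne comes from propargyl alcohol by silylation and silver-catalysed bromination.

Key step: step 4

Remark: the target is achiral, and the bridged lactone of the key step forms as a racemate whose two bridgehead stereocentres vanish on loss of CO2, so no stereocontrol is planned.

**Route**

Step 1
Reactants: 1 coumalic acid; 2 N-bromosuccinimide
Product: 3 3,5-dibromo-2H-pyran-2-one
Conditions: NBS (2.5 equiv), LiOAc, MeCN/H2O, rt
Reagents that add atoms: N-bromosuccinimide 2, O=C1CCC(=O)N1Br
Why: Hunsdiecker-type bromodecarboxylation replaces the C5 carboxylate by bromine with loss of CO2, and the nucleophilic C3 of the pyrone takes the second bromine by electrophilic substitution, a known preparation of this pyrone.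

Step 2
Reactants: 4 prop-2-yn-1-ol; 5 triisopropylsilyl chloride
Product: 6 triisopropyl(prop-2-yn-1-yloxy)silane
Conditions: TIPSCl, imidazole, CH2Cl2, 0 °C → rt
Reagents that add atoms: triisopropylsilyl chloride 5, CC(C)[Si](Cl)(C(C)C)C(C)C
Why: Standard silylation of a primary alcohol with a silyl chloride and imidazole gives a bulky ether that should withstand the later bromination, heating and amide base.

Step 3
Reactants: 6 triisopropyl(prop-2-yn-1-yloxy)silane; 2 N-bromosuccinimide
Product: 7 [(3-bromoprop-2-yn-1-yl)oxy]triisopropylsilane
Conditions: NBS, AgNO3 (10 mol%), acetone, rt, dark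
Reagents that add atoms: N-bromosuccinimide 2, O=C1CCC(=O)N1Br
Why: Silver-catalysed electrophilic bromination of a terminal alkyne (a silver acetylide captured by the N-bromo imide) is a routine way to 1-bromoalkynes and leaves the silyl ether untouched.

Step 4
Reactants: 3 3,5-dibromo-2H-pyran-2-one; 7 [(3-bromoprop-2-yn-1-yl)oxy]triisopropylsilane
Product: 9 triisopropyl[(2,3,5-tribromobenzyl)oxy]silane, via bridged tribromo lactone 8 (not isolated)
Conditions: 7 (3 equiv), 2,6-di-tert-butyl-4-methylphenol (cat.), PhMe, sealed tube, 150 °C
Reagents that add atoms: none
Why: Proposed new method: the electron-poor diene of pyrone 3 (C3=C4–C5=C6) and the triple bond of 7 should combine in a concerted but asynchronous thermal [4+2] cycloaddition to the bridged dienyl lactone 8, which at the reaction temperature expels CO2 by retro-[4+2] reaction and so delivers arene 9. The closest known reaction type is the Diels–Alder/decarboxylation of 2-pyrones with alkynes, together with the cycloadditions of 3,5-dibromo-2-pyrone with alkenes of either polarity; a 1-bromoalkyne as the 2π partner and its orientation are untested. The benzene ring is closed by an intermolecular [4+2] cycloaddition that forms the C2–C3 and C4–C5 bonds of the target skeleton and becomes aromatic by cycloreversion, so the two bridgehead stereocentres of racemic 8 are lost and no stereocentre has to be controlled. The selectivity that matters is regiochemical: the alkyne carbon bearing bromine must bond to the brominated pyrone C3. This is expected because halogenated 2-pyrones bond first through C6, here to the alkyne carbon remote from bromine (the more nucleophilic end of a haloalkyne), leaving developing charge or spin on the bromine-bearing alkyne carbon and on pyrone C3 next to bromine and the lactone carbonyl, and because the bulky CH2OSi(iPr)3 arm then sits beside the bridgehead C–H and not beside the bridgehead C–Br. All three bromines stay on sp2 carbons, so no electrophilic bromination of the ring is needed, and the reverse orientation would give the 2,4,6-tribromobenzyl isomer, to be removed by chromatography.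

Step 5
Reactants: 9 triisopropyl[(2,3,5-tribromobenzyl)oxy]silane
Product: 12 2,3,6-tribromo-4-{[(triisopropylsilyl)oxy]methyl}phenol, via aryllithium 10 (not isolated), via lithium aryl(triisopropoxy)borate 11 (not isolated)
Conditions: B(OiPr)3, then LiN(iPr)2, THF, −78 °C; then AcOH, 30% aq. H2O2, 0 °C → rt
Reagents that add atoms: hydrogen peroxide, OO
Why: Directed ortho-lithiation removes the ring proton flanked by two bromines, the most acidic site, and the borate present in the flask should trap the aryllithium before LiBr loss or bromine migration, after which the known boron-to-oxygen aryl shift on peroxide oxidation gives the phenol with the silyl ether and C–Br bonds intact.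

Step 6
Reactants: 12 2,3,6-tribromo-4-{[(triisopropylsilyl)oxy]methyl}phenol
Product: 13 2,3,6-tribromo-4-(hydroxymethyl)phenol
Conditions: Bu4NF, AcOH, THF, 0 °C → rt
Reagents that add atoms: none
Why: Fluoride-induced desilylation, driven by the strong Si–F bond and buffered with acetic acid so that the acidic tribromophenol is not held as its phenoxide, should free the benzylic alcohol without touching the aryl bromides.

**Compound list**
1 | coumalic acid (2-oxo-2H-pyran-5-carboxylic acid) | OC(=O)C1=COC(=O)C=C1 | starting material
2 | N-bromosuccinimide | O=C1CCC(=O)N1Br | starting material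
3 | 3,5-dibromo-2H-pyran-2-one | O=C1OC=C(Br)C=C1Br | intermediate
4 | prop-2-yn-1-ol (propargyl alcohol) | C#CCO | starting material
5 | triisopropylsilyl chloride | CC(C)[Si](Cl)(C(C)C)C(C)C | starting material
6 | triisopropyl(prop-2-yn-1-yloxy)silane | CC(C)[Si](OCC#C)(C(C)C)C(C)C | intermediate
7 | [(3-bromoprop-2-yn-1-yl)oxy]triisopropylsilane | CC(C)[Si](OCC#CBr)(C(C)C)C(C)C | intermediate
8 | 4,5,7-tribromo-6-{[(triisopropylsilyl)oxy]methyl}-2-oxabicyclo[2.2.2]octa-5,7-dien-3-one (racemic, one enantiomer drawn; not isolated) | O=C1O[C@@H]2C(Br)=C[C@@]1(Br)C(Br)=C2CO[Si](C(C)C)(C(C)C)C(C)C | intermediate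
9 | triisopropyl[(2,3,5-tribromobenzyl)oxy]silane | CC(C)[Si](OCc1cc(Br)cc(Br)c1Br)(C(C)C)C(C)C | intermediate
10 | (2,3,6-tribromo-4-{[(triisopropylsilyl)oxy]methyl}phenyl)lithium (not isolated) | [Li]c1c(Br)cc(CO[Si](C(C)C)(C(C)C)C(C)C)c(Br)c1Br | intermediate
11 | lithium triisopropoxy(2,3,6-tribromo-4-{[(triisopropylsilyl)oxy]methyl}phenyl)borate (not isolated) | [Li+].CC(C)O[B-](OC(C)C)(OC(C)C)c1c(Br)cc(CO[Si](C(C)C)(C(C)C)C(C)C)c(Br)c1Br | intermediate
12 | 2,3,6-tribromo-4-{[(triisopropylsilyl)oxy]methyl}phenol | Oc1c(Br)cc(CO[Si](C(C)C)(C(C)C)C(C)C)c(Br)c1Br | intermediate
13 | 2,3,6-tribromo-4-(hydroxymethyl)phenol | OCc1cc(Br)c(O)c(Br)c1Br | target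

**Step count**
Total steps: 6. Longest linear sequence: 5 steps (steps 2, 3, 4, 5, 6, from propargyl alcohol); the pyrone branch is 4 steps (steps 1, 4, 5, 6).

**Steps most likely to fail**

1. Step 4 (proposed new method). The cycloaddition may be too slow to compete with thermal decay of the pyrone, or the alkyne may add in the reverse orientation so that the benzylic arm ends up between two bromines. The fallback uses known chemistry and gives up the cycloaddition. It sets out from triisopropylsilyl chloride 5, the one route compound it keeps, together with purchased 2-amino-3,5-dibromobenzaldehyde F1, and comes back to the route at 9. A Sandmeyer-type bromodediazoniation of the amine (tBuONO, CuBr2, MeCN, 60 °C) should give 2,3,5-tribromobenzaldehyde F2. Reduction with NaBH4 in MeOH at 0 °C should give (2,3,5-tribromophenyl)methanol F3. Silylation with 5 and imidazole in CH2Cl2 then gives 9 with the bromine pattern fixed by the starting arene.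

2. Step 5. The aryllithium may lose LiBr or let a bromine migrate before it is trapped, or the crowded, electron-poor borate may be protonated off the ring before oxygen insertion. The fallback replaces the boron relay by direct electrophilic oxygenation of the carbanion. It sets out from 9 and comes back at 12. Lithiation with LiN(iPr)2 in THF at −78 °C without borate gives aryllithium 10, which is quenched with bis(trimethylsilyl) peroxide to give trimethyl(2,3,6-tribromo-4-{[(triisopropylsilyl)oxy]methyl}phenoxy)silane F4. Brief treatment with K2CO3 in MeOH at 0 °C cleaves the aryl O–SiMe3 bond only and gives 12.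

3. Step 1. The second bromination may stop short or overrun, leaving a mixture of mono- and dibrominated pyrones that is wasteful to separate. The fallback installs the two bromines in separate operations. It sets out from 1 and comes back at 3. Bromodecarboxylation with one equivalent of NBS and LiOAc in MeCN/H2O should give 5-bromo-2H-pyran-2-one F5. Addition of Br2 in CH2Cl2 followed by elimination with Et3N then places the bromine on C3 and gives 3.

**Further compounds**
F1 | step 4 | 2-amino-3,5-dibromobenzaldehyde | Nc1c(Br)cc(Br)cc1C=O
F2 | step 4 | 2,3,5-tribromobenzaldehyde | O=Cc1cc(Br)cc(Br)c1Br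
F3 | step 4 | (2,3,5-tribromophenyl)methanol | OCc1cc(Br)cc(Br)c1Br
F4 | step 5 | trimethyl(2,3,6-tribromo-4-{[(triisopropylsilyl)oxy]methyl}phenoxy)silane | C[Si](C)(C)Oc1c(Br)cc(CO[Si](C(C)C)(C(C)C)C(C)C)c(Br)c1Br
F5 | step 1 | 5-bromo-2H-pyran-2-one | O=C1OC=C(Br)C=C1
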